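At early times each flask below holds starting material, reagent and the two catalysts, and the target has to come through the open intermediate.

all flasks: starting material 0.50 mM; reagent 1.50 equiv; free catalyst 2.5 mol%; second catalyst 1 mol%; time 40 s
- gamma: temperature 110 °C
- zeta: temperature 50 °C
- beta: temperature 80 °C
- alpha: temperature 20 °C

    free catalyst + target → free catalyst + over-reaction product (k1 = 188 M⁻¹ s⁻¹, Ea1 = 43.0 kJ mol⁻¹)
    starting material + free catalyst → free catalyst + open intermediate (k2 = 1360 M⁻¹ s⁻¹, Ea2 = 41.0 kJ mol⁻¹)
    second catalyst + open intermediate ⇌ catalyst intermediate (K3 = 8660 M⁻¹, k3 = 4800 M⁻¹ s⁻¹, Ea3 = 23.0 kJ mol⁻¹, ΔH3 = −17.0 kJ mol⁻¹)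
    reagent + catalyst intermediate → second catalyst + target (k4 = 1670 M⁻¹ s⁻¹, Ea4 = 38.0 kJ mol⁻¹)
    (constants at 20 °C)

- constants are those at 20 °C; use the activation energies and enthalpies for any other temperature

- the flask with the highest amount of target, in percent of the starting material charged ("all alike" if they lie within 1.5 percentage points) (gamma / zeta / beta / alpha / all alike)
- final target, as a percentage of the starting material charged, in gamma
- final target, as a percentage of the starting material charged, in zeta
- final target, as a percentage of the starting material charged, in beta
- final target, as a percentage of the starting material charged, in alpha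

The hand reckoning goes as far as zeta, at 50 °C. Free catalyst comes back from both steps that use it, so in zeta its amount stays at the charge and those steps are pseudo-first-order: starting material opens at 0.0810 s⁻¹, leaving 3.92% of the charge after 40 s, and target over-reacts at κ = 0.0121 s⁻¹.

Between them stands the second catalyst. With open intermediate at 0.5 of the charge, each second-catalyst site in zeta captures at 2.88 s⁻¹, lets go at 2.54 s⁻¹ and turns over with the full reagent at 5.33 s⁻¹. The bound share is capture over the sum of the three, and the loading times that share times the turnover gives J = 0.0143 s⁻¹. Opening is faster than this, so open intermediate piles up and J acts as a steady feed of target.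

The balance dP/dt = J − κP then integrates to P = (J/κ)(1 − e^(−κt)), which gives 45.3% for zeta. The assumed fill holds up: at the midpoint, opened minus passed is 51.6% of the charge.

The weak link is the reagent, taken at full charge. At the midpoint of zeta the reckoning puts it near 1.21, not 1.50 equiv, so the turnover falls to 4.31 s⁻¹. The reforged gate flux, the share of the charge that the second catalyst passes per second, is 0.0128 s⁻¹. The closed form then gives 40.5% target in zeta.

The forecast names zeta as best, with 4.5% in gamma, 42% in zeta, 30% in beta and 12% in alpha, on the grounds of “rough consecutive-reaction estimates with saturation of the second catalyst”. Its zeta figure lies above the hand figure.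

The simulation gives 3.54% in gamma, 39.0% in zeta, 30.2% in beta and 10.5% in alpha, so zeta stands highest, and the forecast holds on every question.

The gate flux over 40 s comes to 51.2% of the charge in zeta, and target plus over-reaction product there stand at 48.5%. The neighbour of zeta charged with 4 mol% of second catalyst has its gate widened in proportion, to 204% over the run, twice the 96.1% opened. The feed therefore follows opening itself, decaying at 0.0810 s⁻¹ from the start, and the same balance integrated with that feed gives 67.9% target. That neighbour ends with 66.5% target, 20.7% over-reaction product and 8.50% open intermediate.

(The numbers of this flask are made up.)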